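3 amounts are asked of the flask after 3.0 d, and the dawn run is the one run to reason from.

- dawn: starting material 0.020 M; reagent 0.012 M; run made earlier
- flask: starting material 0.020 M; reagent 0.0240 M; time 3.0 d

dawn run (percent of the starting material charged)

| time / h | starting material / % | first product / % | double product / % |
|---|---|---|---|
| 1.00 | 85.2 | 9.3 | 0 |
| 2.00 | 77.6 | 14.9 | 3.0 |
| 2.50 | 73.3 | 15.2 | 1.3 |
| 4.00 | 66.3 | 18.0 | 2.4 |
| 6.00 | 58.4 | 21.8 | 2.4 |
| 10.0 | 52.3 | 23.6 | 1.6 |
| 15.0 | 44.5 | 24.1 | 2.3 |

(standard deviation of a reading: 1 percentage point)

- a reading or a percentage of first product counts all its forms, free or not

* amount of starting material at 3.0 d, in percent of the starting material charged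
* amount of first product at 3.0 d, in percent of the starting material charged
* amount of double product at 3.0 d, in percent of the starting material charged

In the dawn run, first and double product together grow at 0.0930 h⁻¹ of the charge over the first hour, but at 0.00545 h⁻¹ between 4.00 h and 15.0 h: a slowing by a factor of 17.1, as read. Starting material, at 52.3% by 10.0 h, gives a factor of 1.91. The products at the last reading hold a share Y of 0.478 of the reagent charged, double product counting two reagent, so reagent used for them gives a factor of 1.92. A factor of 4.65 remains.

My own reckoning takes this as reagent lost against itself, at a rate following its square. The waste ratio w is then the rate of that loss over the rate of reagent's use on starting material, at the start, a kind of selectivity factor. With starting material held constant, Y = ln(1+w)/w, and the dawn share, taken as final, gives w = 2.78. The flask's reagent charge multiplies w by 2.00, to 5.57, so Y falls to 0.338. Double product enters as a correction at its dawn share of the products, 8.71%, and counts two reagent, so the products total 37.3%, which leaves 34.1% first product and 3.25% double product.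

The forecast differs, giving 3% starting material, 55% first product and 4% double product, on the view that “each first product holds a second reagent”.

The flask gives 33.3% starting material, 32.8% first product and 3.53% double product, with 0% of its reagent left.

    crystals ⇌ first product, rate k1*(cs1 - [first product]) while solid is left; crystals form when [first product] > cs1 (solubility = 0.660 mM, k = 21.3 h⁻¹)
    reagent + first product → double product (k = 26.9 M⁻¹ h⁻¹)
    2 reagent → self-condensation product (k = 28.2 M⁻¹ h⁻¹)
    starting material + reagent → first product (k = 13.7 M⁻¹ h⁻¹)
    starting material ⇌ dormant form (K = 0.910, k = 0.0475 h⁻¹)

The flask's products total 36.3%, against 37.3% reckoned and 59.0% in the forecast. In the neighbour flask charged with 0.041 M of reagent, the same scaling carries w to 9.51 and Y to 0.247, which reckons 46.6% of products. That neighbour holds 39.2% first product and 4.72% double product after 3.00 d, together 43.9%.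

(The runs are calculated with made-up constants, noise included.)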